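C1 = CHBr, C2 = CMe2, C3 = CHCl, C4 = CH2, C5 = ring =CH, C6 = ring =C, C7 = CHCl and C8 = CH2Br of the side chain. The strategy rests on C6 of the C5=C6 alkene in the single cyclohexene ring, which is flanked by two heteroatom-bearing carbons (C1 and C7). Read as C1–OH and C7=O, this array is a 2-acylcyclohex-2-en-1-ol, a cyclic Morita–Baylis–Hillman adduct.
The C1–Br, C7–Cl and C8–Br bonds are traced back to C–O bonds, with inversion at C1 and C7. The C7 carbinol comes from the C7 ketone by reagent-controlled reduction.
The only ring is closed after the whole C1–C8 chain is in place. The closure forms the C1–C6 bond: hydride adds to C5 of an acyclic ynone–aldehyde and the resulting allenolate is captured by the C1 aldehyde.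
The chain is joined linearly from three pieces. Methyl 3,3-dimethylpent-4-enoate gives C1–C4 (its vinyl group masks the C1 aldehyde), trimethylsilylacetylene gives C5–C6 by SN2 at C4, and methyl glycolate gives C7–C8 by acylation at C6.
C3–Cl is set first, by enamine-catalysed α-chlorination while C4 is an aldehyde, so no substitution is ever attempted at the neopentyl C3.
Key step: step 10

Assumption: the (2S,5S) antipode of 2,5-diphenylpyrrolidine is taken to give the (R)-2-chloroaldehyde (chlorine enters anti to the phenyl group lying syn to the enamine double bond); the sense would be checked on the chloro alcohol of step 2 and the (2R,5R) amine used if it proved opposite.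

Step 1
Reactants: 1 methyl 3,3-dimethylpent-4-enoate
Product: 2 3,3-dimethylpent-4-enal
Conditions: i-Bu2AlH (1.05 equiv), CH2Cl2, −78 °C; MeOH, then aqueous potassium sodium tartrate; the volatile aldehyde is kept as a dried CH2Cl2 solution
Reagents that add atoms: none
Why: Partial reduction of an ester with i-Bu2AlH, in which the aluminium hemiacetal is stable at −78 °C until the quench, so reduction should stop at the aldehyde and the isolated vinyl group is not hydroaluminated.

Step 2
Reactants: 2 3,3-dimethylpent-4-enal
Product: 4 (R)-2-chloro-3,3-dimethylpent-4-en-1-ol, via (R)-2-chloro-3,3-dimethylpent-4-enal 3 (not isolated)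
Conditions: NCS (1.3 equiv), (2S,5S)-2,5-diphenylpyrrolidine (20 mol %), CH2Cl2, 0 °C → rt; then MeOH, NaBH4, 0 °C
Reagents that add atoms: N-chlorosuccinimide, O=C1CCC(=O)N1Cl
Why: Enamine-catalysed electrophilic α-chlorination, in which the C2-symmetric amine exposes one enamine face to NCS and so sets C3 (R in 3 and 4, later 4S of the ring); tert-alkyl acetaldehydes lie within the known scope, and immediate NaBH4 reduction fixes the configurationally labile chloroaldehyde.

Step 3
Reactants: 4 (R)-2-chloro-3,3-dimethylpent-4-en-1-ol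
Product: 5 (R)-2-chloro-3,3-dimethylpent-4-en-1-yl trifluoromethanesulfonate
Conditions: Tf2O (1.1 equiv), 2,6-lutidine (1.3 equiv), CH2Cl2, −78 → −40 °C; cold work-up, used at once
Reagents that add atoms: trifluoromethanesulfonic anhydride, O=S(=O)(OS(=O)(=O)C(F)(F)F)C(F)(F)F
Why: O-Sulfonylation of a primary alcohol with a hindered pyridine base, the neighbouring electron-withdrawing C–Cl bond slowing ionisation enough for brief handling while the stereocentre is untouched.

Step 4
Reactants: 5 (R)-2-chloro-3,3-dimethylpent-4-en-1-yl trifluoromethanesulfonate; 6 trimethylsilylacetylene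
Product: 8 (S)-(4-chloro-5,5-dimethylhept-6-en-1-yn-1-yl)trimethylsilane, via lithium trimethylsilylacetylide 7 (not isolated)
Conditions: 6 (1.5 equiv), n-BuLi (1.45 equiv), THF, −78 °C; then DMPU and 5, −78 → −20 °C
Reagents that add atoms: none
Why: SN2 alkylation of a lithium acetylide by a primary triflate forms C4–C5; the very good leaving group offsets the β-branching at C3, the neopentyl secondary chloride is inert to substitution, and the low temperature holds back E2 loss of triflic acid.

Step 5
Reactants: 8 (S)-(4-chloro-5,5-dimethylhept-6-en-1-yn-1-yl)trimethylsilane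
Product: 9 (S)-4-chloro-3,3-dimethylhept-1-en-6-yne
Conditions: K2CO3 (0.2 equiv), MeOH, 0 °C → rt
Reagents that add atoms: none
Why: Base-catalysed protodesilylation of an alkynylsilane by methanol, under conditions too mild to eliminate HCl from the hindered secondary chloride.

Step 6
Reactants: 10 methyl glycolate
Product: 11 methyl 2-(tert-butyldimethylsilyloxy)acetate
Conditions: TBSCl, imidazole, CH2Cl2, 0 °C → rt
Reagents that add atoms: tert-butyldimethylsilyl chloride, CC(C)(C)[Si](C)(C)Cl
Why: Imidazole-promoted silylation of an unhindered primary alcohol, a standard protection that masks the C8 oxygen up to the endgame.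

Step 7
Reactants: 11 methyl 2-(tert-butyldimethylsilyloxy)acetate
Product: 12 2-(tert-butyldimethylsilyloxy)-N-methoxy-N-methylacetamide
Conditions: MeNH(OMe)·HCl (1.5 equiv), i-PrMgCl (3.0 equiv), THF, −20 → 0 °C
Reagents that add atoms: N,O-dimethylhydroxylamine hydrochloride, CNOC.Cl
Why: Aminolysis of the ester by the magnesium amide of N,O-dimethylhydroxylamine, the usual direct ester to N-methoxy-N-methylamide conversion, which the silyl ether tolerates.

Step 8
Reactants: 9 (S)-4-chloro-3,3-dimethylhept-1-en-6-yne; 12 2-(tert-butyldimethylsilyloxy)-N-methoxy-N-methylacetamide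
Product: 15 (S)-1-(tert-butyldimethylsilyloxy)-6-chloro-7,7-dimethylnon-8-en-3-yn-2-one, via lithium acetylide 13 (not isolated), via lithium hemiaminal adduct 14 (not isolated)
Conditions: 9, n-BuLi (1.0 equiv), THF, −78 °C; 12 (1.1 equiv), −78 → 0 °C; AcOH in THF, −78 °C
Reagents that add atoms: none
Why: Acylation of a lithium acetylide by an N-methoxy-N-methylamide forms C6–C7; chelated adduct 14 persists until the quench, so no second addition occurs, and the base-sensitive ynone is released only under acidic conditions that also keep the liberated amine from adding to it.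

Step 9
Reactants: 15 (S)-1-(tert-butyldimethylsilyloxy)-6-chloro-7,7-dimethylnon-8-en-3-yn-2-one
Product: 17 (S)-8-(tert-butyldimethylsilyloxy)-3-chloro-2,2-dimethyl-7-oxooct-5-ynal, via secondary ozonide 16 (not isolated)
Conditions: O3, CH2Cl2, −78 °C (Sudan red 7B as end-point dye); Me2S, −78 °C → rt
Reagents that add atoms: ozone, [O-][O+]=O
Why: Ozonolysis with reductive work-up, in which electrophilic ozone should consume the monosubstituted alkene long before the acyl-deactivated alkyne; Me2S is chosen because a phosphine would add to the ynone.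

Step 10
Reactants: 17 (S)-8-(tert-butyldimethylsilyloxy)-3-chloro-2,2-dimethyl-7-oxooct-5-ynal
Product: 20 1-[(4S,6R)-4-chloro-6-hydroxy-5,5-dimethylcyclohex-1-en-1-yl]-2-(tert-butyldimethylsilyloxy)ethan-1-one (hydroxyl cis to chlorine), via copper allenolate 18 (not isolated), via copper aldolate 19 (not isolated)
Conditions: [(Ph3P)CuH]6 (0.18 equiv, about 1.1 hydride equiv), degassed dry toluene, −40 → −10 °C; saturated aqueous NH4Cl
Reagents that add atoms: none
Why: Monovalent copper hydride should deliver hydride to C5 of the ynone much faster than to the hindered C1 aldehyde, giving copper allenolate 18, whose C6 is nucleophilic in the plane that holds H and C4 on C5. C6 then adds to the C1 carbonyl carbon to form the C1–C6 bond and aldolate 19, and because the tether can reach C6 only from the C4 side, C4 and C1 end up cis on the new C5=C6 alkene as the ring requires. The closest known reaction type is the [(Ph3P)CuH]6-induced reductive aldol cyclization of alkynones carrying a tethered ketone, the reductive counterpart of the intramolecular Morita–Baylis–Hillman reaction, and the aldehyde used here is simply the more electrophilic acceptor. The one six-membered ring closes in the 6-(enolexo)-exo-trig mode, assisted by the gem-dimethyl group at C2. The new C1 stereocentre is controlled by C3: in the half-chair transition state C3–Cl lies equatorial and the aldehyde oxygen takes the pseudo-equatorial site from which it can share copper with the C7 oxygen, which places C1–O cis to C3–Cl (6R). The step needs conjugate reduction before aldehyde reduction, no second hydride addition and no loss of HCl, and these are secured by the quaternary C2 next to the non-enolisable aldehyde, by one hydride equivalent at low temperature and by the non-basic reagent.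

Step 11
Reactants: 20 1-[(4S,6R)-4-chloro-6-hydroxy-5,5-dimethylcyclohex-1-en-1-yl]-2-(tert-butyldimethylsilyloxy)ethan-1-one
Product: 21 2-(tert-butyldimethylsilyloxy)-1-[(4S,6R)-6-(tert-butyldimethylsilyloxy)-4-chloro-5,5-dimethylcyclohex-1-en-1-yl]ethan-1-one
Conditions: TBSOTf (1.3 equiv), 2,6-lutidine (2 equiv), CH2Cl2, −78 → 0 °C
Reagents that add atoms: tert-butyldimethylsilyl trifluoromethanesulfonate, CC(C)(C)[Si](C)(C)OS(=O)(=O)C(F)(F)F
Why: Silylation of a hindered secondary alcohol with a silyl triflate; the weak, hindered base should trigger neither retro-aldol cleavage nor vinylogous loss of HCl from the γ-CH2/δ-Cl enone.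

Step 12
Reactants: 21 2-(tert-butyldimethylsilyloxy)-1-[(4S,6R)-6-(tert-butyldimethylsilyloxy)-4-chloro-5,5-dimethylcyclohex-1-en-1-yl]ethan-1-one
Product: 22 (1R)-2-(tert-butyldimethylsilyloxy)-1-[(4S,6R)-6-(tert-butyldimethylsilyloxy)-4-chloro-5,5-dimethylcyclohex-1-en-1-yl]ethan-1-ol
Conditions: (R)-1-methyl-3,3-diphenyltetrahydro-1H,3H-pyrrolo[1,2-c][1,3,2]oxazaborole (0.3 equiv), BH3·SMe2 (1.0 equiv), THF, −30 °C; MeOH
Reagents that add atoms: none
Why: Corey–Bakshi–Shibata reduction, in which the ketone binds the catalyst boron anti to its larger substituent (here the crowded cyclohexenyl group, not CH2OTBS), so the (R)-catalyst should give the (7R)-alcohol under reagent control by the 1,2-reduction that is normal for enones.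

Step 13
Reactants: 22 (1R)-2-(tert-butyldimethylsilyloxy)-1-[(4S,6R)-6-(tert-butyldimethylsilyloxy)-4-chloro-5,5-dimethylcyclohex-1-en-1-yl]ethan-1-ol
Product: 23 (4S,6S)-6-(tert-butyldimethylsilyloxy)-1-[(1S)-2-(tert-butyldimethylsilyloxy)-1-chloroethyl]-4-chloro-5,5-dimethylcyclohex-1-ene
Conditions: PPh3 (1.5 equiv), NCS (1.5 equiv), THF, −20 → 0 °C
Reagents that add atoms: N-chlorosuccinimide, O=C1CCC(=O)N1Cl
Why: Appel-type chlorination, in which the salt formed from PPh3 and NCS activates the only free hydroxyl and chloride displaces it by SN2 with inversion ((7R)-OH to (7S)-Cl); the inductive pull of the C8 oxygen disfavours ionisation and the low temperature limits SN2' attack at C5.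

Step 14
Reactants: 23 (4S,6S)-6-(tert-butyldimethylsilyloxy)-1-[(1S)-2-(tert-butyldimethylsilyloxy)-1-chloroethyl]-4-chloro-5,5-dimethylcyclohex-1-ene
Product: 24 (1S,5S)-5-chloro-2-[(1S)-1-chloro-2-hydroxyethyl]-6,6-dimethylcyclohex-2-en-1-ol
Conditions: HF·pyridine, pyridine, THF, 0 °C → rt (polypropylene vessel)
Reagents that add atoms: none
Why: Fluoride-induced cleavage of both silyl ethers under weakly acidic conditions, chosen because a basic fluoride source would close the C7/C8 chlorohydrin to an epoxide or eliminate HCl, and no stereocentre is involved.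

Step 15
Reactants: 24 (1S,5S)-5-chloro-2-[(1S)-1-chloro-2-hydroxyethyl]-6,6-dimethylcyclohex-2-en-1-ol
Product: 26 (4S,6R)-6-bromo-1-[(1S)-2-bromo-1-chloroethyl]-4-chloro-5,5-dimethylcyclohex-1-ene (CNP0105443.4), via C8 monobromide 25 (not isolated)
Conditions: CBr4 (3 equiv), PPh3 (3 equiv), CH2Cl2, −20 °C → rt
Reagents that add atoms: carbon tetrabromide, BrC(Br)(Br)Br
Why: Appel bromination, in which excess reagent activates both hydroxyls, primary C8 reacts first (25), and bromide then displaces the allylic C1 group by SN2 with inversion along the axial line on the face that carries only the axial C3–H, so the cis alcohol should give the pseudoaxial bromide trans to C3–Cl (6R).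

Compound list
1 | methyl 3,3-dimethylpent-4-enoate | C=CC(C)(C)CC(=O)OC | starting material
2 | 3,3-dimethylpent-4-enal | C=CC(C)(C)CC=O | intermediate
3 | (R)-2-chloro-3,3-dimethylpent-4-enal | C=CC(C)(C)[C@@H](Cl)C=O | intermediate
4 | (R)-2-chloro-3,3-dimethylpent-4-en-1-ol | C=CC(C)(C)[C@@H](Cl)CO | intermediate
5 | (R)-2-chloro-3,3-dimethylpent-4-en-1-yl trifluoromethanesulfonate | C=CC(C)(C)[C@@H](Cl)COS(=O)(=O)C(F)(F)F | intermediate
6 | trimethylsilylacetylene | C#C[Si](C)(C)C | starting material
7 | lithium trimethylsilylacetylide | [Li]C#C[Si](C)(C)C | intermediate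
8 | (S)-(4-chloro-5,5-dimethylhept-6-en-1-yn-1-yl)trimethylsilane | C=CC(C)(C)[C@@H](Cl)CC#C[Si](C)(C)C | intermediate
9 | (S)-4-chloro-3,3-dimethylhept-1-en-6-yne | C=CC(C)(C)[C@@H](Cl)CC#C | intermediate
10 | methyl glycolate | COC(=O)CO | starting material
11 | methyl 2-(tert-butyldimethylsilyloxy)acetate | COC(=O)CO[Si](C)(C)C(C)(C)C | intermediate
12 | 2-(tert-butyldimethylsilyloxy)-N-methoxy-N-methylacetamide | CON(C)C(=O)CO[Si](C)(C)C(C)(C)C | intermediate
13 | lithium acetylide of 9 (lithium on the terminal alkyne carbon C6) | C=CC(C)(C)[C@@H](Cl)CC#C[Li] | intermediate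
14 | lithium hemiaminal adduct of 13 and 12 (C7 bears OLi, N(OMe)Me, CH2OTBS and the alkynyl chain; C7 configuration not defined) | C=CC(C)(C)[C@@H](Cl)CC#CC(O[Li])(CO[Si](C)(C)C(C)(C)C)N(C)OC | intermediate
15 | (S)-1-(tert-butyldimethylsilyloxy)-6-chloro-7,7-dimethylnon-8-en-3-yn-2-one | C=CC(C)(C)[C@@H](Cl)CC#CC(=O)CO[Si](C)(C)C(C)(C)C | intermediate
16 | secondary ozonide of 15 (3-substituted 1,2,4-trioxolane; acetal carbon not defined) | C1OC(OO1)C(C)(C)[C@@H](Cl)CC#CC(=O)CO[Si](C)(C)C(C)(C)C | intermediate
17 | (S)-8-(tert-butyldimethylsilyloxy)-3-chloro-2,2-dimethyl-7-oxooct-5-ynal | O=CC(C)(C)[C@@H](Cl)CC#CC(=O)CO[Si](C)(C)C(C)(C)C | intermediate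
18 | copper allenolate (C5=C6=C7–OCu; phosphine ligand omitted, axis not defined) | O=CC(C)(C)[C@@H](Cl)CC=C=C(O[Cu])CO[Si](C)(C)C(C)(C)C | intermediate
19 | copper aldolate of 20 (C1–OCu; phosphine ligand omitted) | CC1(C)[C@@H](Cl)CC=C(C(=O)CO[Si](C)(C)C(C)(C)C)[C@H]1O[Cu] | intermediate
20 | 1-[(4S,6R)-4-chloro-6-hydroxy-5,5-dimethylcyclohex-1-en-1-yl]-2-(tert-butyldimethylsilyloxy)ethan-1-one | CC1(C)[C@@H](Cl)CC=C(C(=O)CO[Si](C)(C)C(C)(C)C)[C@H]1O | intermediate
21 | 2-(tert-butyldimethylsilyloxy)-1-[(4S,6R)-6-(tert-butyldimethylsilyloxy)-4-chloro-5,5-dimethylcyclohex-1-en-1-yl]ethan-1-one | CC1(C)[C@@H](Cl)CC=C(C(=O)CO[Si](C)(C)C(C)(C)C)[C@H]1O[Si](C)(C)C(C)(C)C | intermediate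
22 | (1R)-2-(tert-butyldimethylsilyloxy)-1-[(4S,6R)-6-(tert-butyldimethylsilyloxy)-4-chloro-5,5-dimethylcyclohex-1-en-1-yl]ethan-1-ol | CC1(C)[C@@H](Cl)CC=C([C@@H](O)CO[Si](C)(C)C(C)(C)C)[C@H]1O[Si](C)(C)C(C)(C)C | intermediate
23 | (4S,6S)-6-(tert-butyldimethylsilyloxy)-1-[(1S)-2-(tert-butyldimethylsilyloxy)-1-chloroethyl]-4-chloro-5,5-dimethylcyclohex-1-ene | CC1(C)[C@@H](Cl)CC=C([C@H](Cl)CO[Si](C)(C)C(C)(C)C)[C@H]1O[Si](C)(C)C(C)(C)C | intermediate
24 | (1S,5S)-5-chloro-2-[(1S)-1-chloro-2-hydroxyethyl]-6,6-dimethylcyclohex-2-en-1-ol | CC1(C)[C@@H](Cl)CC=C([C@H](Cl)CO)[C@H]1O | intermediate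
25 | (1S,5S)-2-[(1S)-2-bromo-1-chloroethyl]-5-chloro-6,6-dimethylcyclohex-2-en-1-ol | CC1(C)[C@@H](Cl)CC=C([C@H](Cl)CBr)[C@H]1O | intermediate
26 | (4S,6R)-6-bromo-1-[(1S)-2-bromo-1-chloroethyl]-4-chloro-5,5-dimethylcyclohex-1-ene | CC1(C)[C@@H](Cl)CC=C([C@H](Cl)CBr)[C@@H]1Br | target

Total step count: 15. Longest linear sequence: 13 steps (steps 1–5 and 8–15, from 1 to 26). Steps 6 and 7 form the two-step side branch.

Three steps most likely to fail

Step 10.
- **What may go wrong:** Hydride may also reduce the aldehyde or add a second time to the enone. The allenolate may be protonated before it closes. Facial selectivity at C1 may be poor.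
- **Fallback:** Hydride is replaced by iodide as the conjugate nucleophile, the halo-aldol variant of the Morita–Baylis–Hillman reaction, which is known for ynones with tethered aldehydes. It sets out from 17. MgI2 in CH2Cl2 at 0 °C should add iodide to C5, and the magnesium-chelated β-iodoallenolate should close onto C1 to give 1-[(4S,6S)-4-chloro-6-hydroxy-2-iodo-5,5-dimethylcyclohex-1-en-1-yl]-2-(tert-butyldimethylsilyloxy)ethan-1-one F1. This compound has the same spatial arrangement as 20. The vinylic iodine is then exchanged for hydrogen with Bu3SnH (one equivalent, added slowly) and catalytic Pd(PPh3)4 in THF, which the alkyl chloride should survive. The route is rejoined at 20.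

Step 13.
- **What may go wrong:** Chloride may enter at C5 with allylic transposition. The activated alcohol may ionise with erosion of the C7 configuration. Activation may be slow next to the bulky C1 silyl ether.
- **Fallback:** The C7 oxygen is turned into an alkenyl epoxide and opened, instead of being displaced as a phosphonium leaving group. It sets out from 22.
  - Catalytic camphorsulfonic acid in MeOH/CH2Cl2 at 0 °C should remove only the primary silyl group, giving (1R)-1-[(4S,6R)-6-(tert-butyldimethylsilyloxy)-4-chloro-5,5-dimethylcyclohex-1-en-1-yl]ethane-1,2-diol F2.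
  - TsCl, Et3N and catalytic Bu2SnO should sulfonylate the primary hydroxyl to give the C8 monotosylate F3.
  - K2CO3 in MeOH should close the (2R)-oxirane F4 with the C7–O bond retained.
  - Et4NCl with BF3·OEt2 in CH2Cl2 at −78 °C should open the alkenyl epoxide at the allylic C7 with inversion, giving (2S)-2-[(4S,6S)-6-(tert-butyldimethylsilyloxy)-4-chloro-5,5-dimethylcyclohex-1-en-1-yl]-2-chloroethan-1-ol F5.
  - HF·pyridine then frees C1–OH, and the route is rejoined at 24.

Step 15.
- **What may go wrong:** Direct displacement at C1 is slowed by the adjacent quaternary C2. Four processes can therefore compete: allylic transposition with bromide entering at C5, ionisation with loss of configuration, cyclodehydration of the 1,4-related diol to a bicyclic ether, and halide exchange at allylic C7.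
- **Fallback:** The two C–Br bonds are made in separate operations with the other oxygen masked, and the activation at C1 is changed. It sets out from 23.
  - Catalytic camphorsulfonic acid in MeOH/CH2Cl2 at 0 °C should remove only the primary silyl group to give the mono-silyl chloro alcohol F5.
  - CBr4/PPh3 in CH2Cl2 at 0 °C should convert C8–OH into the bromide, giving tert-butyl{[(1S,5S)-2-[(1S)-2-bromo-1-chloroethyl]-5-chloro-6,6-dimethylcyclohex-2-en-1-yl]oxy}dimethylsilane F6.
  - HF·pyridine should then give 25, which is isolated in this variant.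
  - 1-Bromo-N,N,2-trimethylprop-1-en-1-amine in CH2Cl2 at 0 °C should replace C1–OH by bromide with inversion under neutral conditions. This haloenamine method is known to convert allylic alcohols without transposition. The route is rejoined at 26.

Further compounds
F1 | step 10 | 1-[(4S,6S)-4-chloro-6-hydroxy-2-iodo-5,5-dimethylcyclohex-1-en-1-yl]-2-(tert-butyldimethylsilyloxy)ethan-1-one | IC1=C(C(=O)CO[Si](C)(C)C(C)(C)C)[C@@H](O)C(C)(C)[C@@H](Cl)C1
F2 | step 13 | (1R)-1-[(4S,6R)-6-(tert-butyldimethylsilyloxy)-4-chloro-5,5-dimethylcyclohex-1-en-1-yl]ethane-1,2-diol | CC1(C)[C@@H](Cl)CC=C([C@@H](O)CO)[C@H]1O[Si](C)(C)C(C)(C)C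
F3 | step 13 | (2R)-2-[(4S,6R)-6-(tert-butyldimethylsilyloxy)-4-chloro-5,5-dimethylcyclohex-1-en-1-yl]-2-hydroxyethyl 4-methylbenzenesulfonate | CC1(C)[C@@H](Cl)CC=C([C@@H](O)COS(=O)(=O)c2ccc(C)cc2)[C@H]1O[Si](C)(C)C(C)(C)C
F4 | step 13 | (2R)-2-[(4S,6R)-6-(tert-butyldimethylsilyloxy)-4-chloro-5,5-dimethylcyclohex-1-en-1-yl]oxirane | CC1(C)[C@@H](Cl)CC=C([C@@H]2CO2)[C@H]1O[Si](C)(C)C(C)(C)C
F5 | step 13 | (2S)-2-[(4S,6S)-6-(tert-butyldimethylsilyloxy)-4-chloro-5,5-dimethylcyclohex-1-en-1-yl]-2-chloroethan-1-ol | CC1(C)[C@@H](Cl)CC=C([C@H](Cl)CO)[C@H]1O[Si](C)(C)C(C)(C)C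
F6 | step 15 | tert-butyl{[(1S,5S)-2-[(1S)-2-bromo-1-chloroethyl]-5-chloro-6,6-dimethylcyclohex-2-en-1-yl]oxy}dimethylsilane | CC1(C)[C@@H](Cl)CC=C([C@H](Cl)CBr)[C@H]1O[Si](C)(C)C(C)(C)C
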